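The ten-membered ring (numbered C1 = ester carbinol, C2–C8, C9 = free carbinol, C10 = isopropyl carbon) is disconnected at the C(sp3)–C(sp2) bond between the ring methylene C6 and the methyl-bearing alkene carbon C7. One operation, 9-BBN hydroboration followed by intramolecular B-alkyl Suzuki–Miyaura coupling, turns an acyclic iodo-triene into the cyclodeca-3,7-diene. The step exploits the two cis ring alkenes that flank the C5–C6 bridge: C7=C8 enters as a (Z)-alkenyl iodide made from but-2-yn-1-ol, and C3=C4 as part of a terminal (Z)-diene whose geometry is fixed in a temporary dihydropyranone ring. The C9/C10/C1 triad comes from a thiazolidinethione aldol and a reagent-controlled methallylation.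

Key step: step 12

Remark: the target is read as the (1R,3Z,7Z,9S,10R) isomer, i.e. both ring alkenes cis and the C1–O and C9–O substituents trans to the C10–isopropyl.

Step 1
Reactants: 1 but-2-yn-1-ol
Product: 3 (Z)-3-iodobut-2-en-1-ol, via cyclic alkenylalanate 2 (not isolated)
Conditions: NaAlH2(OCH2CH2OMe)2, THF, 0 °C to rt; then I2, THF, −78 °C to rt
Reagents that add atoms: iodine, II
Why: Alkoxide-directed trans-hydroalumination of the propargylic alcohol places aluminium on C3 cis to the carbinol carbon, and iododealumination with retention should give the (Z)-iodoalkene (hydroalumination–iodination).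

Step 2
Reactants: 3 (Z)-3-iodobut-2-en-1-ol
Product: 4 (Z)-3-iodobut-2-enal
Conditions: activated MnO2, CH2Cl2, rt, dark; used at once
Reagents that add atoms: none
Why: Allylic alcohol oxidation with MnO2 is neutral and should leave the (Z)-iodoalkene geometry untouched.

Step 3
Reactants: 5 (R)-4-benzyl-1,3-thiazolidine-2-thione; 6 3-methylbutanoyl chloride
Product: 7 (R)-4-benzyl-3-(3-methylbutanoyl)-1,3-thiazolidine-2-thione
Conditions: Et3N, DMAP (cat.), CH2Cl2, 0 °C to rt
Reagents that add atoms: none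
Why: N-acylation of the thiazolidinethione with an acid chloride under DMAP catalysis is the standard entry to the aldol substrate.

Step 4
Reactants: 7 (R)-4-benzyl-3-(3-methylbutanoyl)-1,3-thiazolidine-2-thione; 4 (Z)-3-iodobut-2-enal
Product: 9 (R)-4-benzyl-3-[(2R,3R,4Z)-3-hydroxy-5-iodo-2-(propan-2-yl)hex-4-enoyl]-1,3-thiazolidine-2-thione, via titanium Z-enolate 8 (not isolated)
Conditions: TiCl4, i-Pr2NEt, N-methyl-2-pyrrolidone, CH2Cl2, 0 °C; then 4, −78 to 0 °C
Reagents that add atoms: none
Why: In this Crimmins titanium aldol, soft enolization gives Z-enolate 8, which should add through a closed chair transition state on the face opposite the benzyl group, so the C9 carbinol and the C10 isopropyl centre form as the Evans-syn pair dictated by the (R)-auxiliary.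

Step 5
Reactants: 9 (R)-4-benzyl-3-[(2R,3R,4Z)-3-hydroxy-5-iodo-2-(propan-2-yl)hex-4-enoyl]-1,3-thiazolidine-2-thione
Product: 10 (R)-4-benzyl-3-[(2R,3R,4Z)-3-(tert-butyldimethylsilyloxy)-5-iodo-2-(propan-2-yl)hex-4-enoyl]-1,3-thiazolidine-2-thione
Conditions: TBSOTf, 2,6-lutidine, CH2Cl2, −78 to 0 °C
Reagents that add atoms: tert-butyldimethylsilyl trifluoromethanesulfonate, CC(C)(C)[Si](C)(C)OS(=O)(=O)C(F)(F)F
Why: Silyl ether protection with the silyl triflate should cap the hindered C9 hydroxyl, which stays masked until the last step so that only C1–O is later acylated.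

Step 6
Reactants: 10 (R)-4-benzyl-3-[(2R,3R,4Z)-3-(tert-butyldimethylsilyloxy)-5-iodo-2-(propan-2-yl)hex-4-enoyl]-1,3-thiazolidine-2-thione
Product: 11 (2R,3R,4Z)-3-(tert-butyldimethylsilyloxy)-5-iodo-2-(propan-2-yl)hex-4-enal
Conditions: i-Bu2AlH, CH2Cl2, −78 °C
Reagents that add atoms: none
Why: N-acylthiazolidinethiones are reduced by i-Bu2AlH directly to aldehydes (reductive auxiliary cleavage), and the cold non-basic conditions should keep the α-centre intact.

Step 7
Reactants: 11 (2R,3R,4Z)-3-(tert-butyldimethylsilyloxy)-5-iodo-2-(propan-2-yl)hex-4-enal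
Product: 12 (4R,5S,6R,7Z)-6-(tert-butyldimethylsilyloxy)-8-iodo-2-methyl-5-(propan-2-yl)nona-1,7-dien-4-ol
Conditions: (+)-Ipc2BOMe [from (−)-α-pinene], 2-methylallylmagnesium chloride, Et2O, −78 °C to rt; then 11, −78 °C; NaOH, H2O2
Reagents that add atoms: 2-methylallylmagnesium chloride, CC(=C)C[Mg]Cl
Why: In this Brown-type asymmetric allylboration the (−)-α-pinene-derived B-methallyl reagent should add through a chair transition state to the Re face of the aldehyde, setting the C1 carbinol syn to the C10 isopropyl group, which is also the face the Felkin–Anh model favours.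

Step 8
Reactants: 12 (4R,5S,6R,7Z)-6-(tert-butyldimethylsilyloxy)-8-iodo-2-methyl-5-(propan-2-yl)nona-1,7-dien-4-ol
Product: 13 (4R,5S,6R,7Z)-6-(tert-butyldimethylsilyloxy)-8-iodo-2-methyl-5-(propan-2-yl)nona-1,7-dien-4-yl prop-2-enoate
Conditions: acryloyl chloride, i-Pr2NEt, DMAP (cat.), CH2Cl2, 0 °C
Reagents that add atoms: acryloyl chloride, C=CC(Cl)=O
Why: DMAP-catalysed esterification of the secondary alcohol with the acid chloride installs the two-carbon tether (future C4 and C5) without touching any stereocentre.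

Step 9
Reactants: 13 (4R,5S,6R,7Z)-6-(tert-butyldimethylsilyloxy)-8-iodo-2-methyl-5-(propan-2-yl)nona-1,7-dien-4-yl prop-2-enoate
Product: 14 (6R)-6-[(3S,4R,5Z)-4-(tert-butyldimethylsilyloxy)-6-iodo-2-methylhept-5-en-3-yl]-4-methyl-5,6-dihydro-2H-pyran-2-one
Conditions: second-generation Grubbs catalyst RuCl2(=CHPh)(PCy3)(H2IMes) (cat.), CH2Cl2, 40 °C, dilute
Reagents that add atoms: none
Why: Ring-closing metathesis of the acrylate with the 1,1-disubstituted alkene should give the six-membered unsaturated lactone, whose ring forces C2 and C5 cis across the new trisubstituted C3=C4 bond, while the trisubstituted iodoalkene is inert to the catalyst.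

Step 10
Reactants: 14 (6R)-6-[(3S,4R,5Z)-4-(tert-butyldimethylsilyloxy)-6-iodo-2-methylhept-5-en-3-yl]-4-methyl-5,6-dihydro-2H-pyran-2-one
Product: 15 (6R)-6-[(3S,4R,5Z)-4-(tert-butyldimethylsilyloxy)-6-iodo-2-methylhept-5-en-3-yl]-4-methyl-5,6-dihydro-2H-pyran-2-ol (anomer mixture)
Conditions: i-Bu2AlH, CH2Cl2, −78 °C
Reagents that add atoms: none
Why: Partial 1,2-reduction of the unsaturated lactone at low temperature should stop at the lactol (lactone-to-lactol reduction).

Step 11
Reactants: 15 (6R)-6-[(3S,4R,5Z)-4-(tert-butyldimethylsilyloxy)-6-iodo-2-methylhept-5-en-3-yl]-4-methyl-5,6-dihydro-2H-pyran-2-ol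
Product: 16 (3Z,6R,7S,8R,9Z)-8-(tert-butyldimethylsilyloxy)-10-iodo-4-methyl-7-(propan-2-yl)undeca-1,3,9-trien-6-ol
Conditions: Ph3PCH3Br, KN(SiMe3)2, THF, 0 °C; then 15, 0 °C to rt
Reagents that add atoms: methyltriphenylphosphonium bromide, C[P+](c1ccccc1)(c1ccccc1)c1ccccc1.[Br-]
Why: Wittig methylenation of the ring-opened hydroxy-enal form of the lactol should deliver the terminal diene with the C3=C4 geometry inherited from the ring and free C1–OH.

Step 12
Reactants: 16 (3Z,6R,7S,8R,9Z)-8-(tert-butyldimethylsilyloxy)-10-iodo-4-methyl-7-(propan-2-yl)undeca-1,3,9-trien-6-ol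
Product: 18 (1R,3Z,7Z,9S,10S)-9-(tert-butyldimethylsilyloxy)-3,7-dimethyl-10-(propan-2-yl)cyclodeca-3,7-dien-1-ol, via alkyl-9-BBN borane 17 (not isolated)
Conditions: 9-BBN (excess), THF, 0 °C to rt; then slow addition (syringe pump) to Pd(dppf)Cl2 (cat.), AsPh3, aq K3PO4, THF/DMF, 50 °C, high dilution
Reagents that add atoms: none
Why: 9-BBN should add to the monosubstituted C5=C6 terminus of the diene with boron on C6 (anti-Markovnikov, steric control) to give the primary homoallylic borane 17, after which zerovalent palladium inserts into the C7–I bond, the base-activated borate transfers its primary alkyl group and reductive elimination forms the C6–C7 bond with retention of the alkenyl geometry. The closest known reaction type is the intramolecular B-alkyl Suzuki–Miyaura macrocyclization of an alkenyl iodide with a 9-BBN alkylborane. The ten-membered carbocycle is closed end to end, by reductive elimination from an eleven-membered alkyl(alkenyl)palladium chelate and not by exo or endo addition to a π bond. No stereocentre is created: the Z geometry at C7=C8 is carried over from the iodoalkene of step 1 and that at C3=C4 from the lactone of step 9, and C1, C9 and C10 are spectators. The step needs chemo- and regioselective hydroboration, secured by the bulk of 9-BBN and the single monosubstituted alkene, and cyclization in preference to oligomerization and β-hydride elimination, secured by slow addition at high dilution, by the two cis alkenes and the syn,syn triad that fold the chain, and by the wide bite angle of dppf.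

Step 13
Reactants: 19 vanillic acid (4-hydroxy-3-methoxybenzoic acid)
Product: 21 4-(tert-butyldimethylsilyloxy)-3-methoxybenzoic acid, via bis-silylated vanillic acid 20 (not isolated)
Conditions: TBSCl, imidazole, DMF, rt; then K2CO3, MeOH/THF/H2O, rt
Reagents that add atoms: tert-butyldimethylsilyl chloride, CC(C)(C)[Si](C)(C)Cl
Why: Exhaustive silylation followed by selective hydrolysis of the labile silyl ester should leave only the phenol protected (silyl ether protection).

Step 14
Reactants: 18 (1R,3Z,7Z,9S,10S)-9-(tert-butyldimethylsilyloxy)-3,7-dimethyl-10-(propan-2-yl)cyclodeca-3,7-dien-1-ol; 21 4-(tert-butyldimethylsilyloxy)-3-methoxybenzoic acid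
Product: 22 (1R,3Z,7Z,9S,10S)-9-(tert-butyldimethylsilyloxy)-3,7-dimethyl-10-(propan-2-yl)cyclodeca-3,7-dien-1-yl 4-(tert-butyldimethylsilyloxy)-3-methoxybenzoate
Conditions: EDC·HCl, DMAP, CH2Cl2, rt
Reagents that add atoms: none
Why: Steglich esterification (carbodiimide activation with DMAP) should acylate the only free hydroxyl, C1–OH, with retention at C1.

Step 15
Reactants: 22 (1R,3Z,7Z,9S,10S)-9-(tert-butyldimethylsilyloxy)-3,7-dimethyl-10-(propan-2-yl)cyclodeca-3,7-dien-1-yl 4-(tert-butyldimethylsilyloxy)-3-methoxybenzoate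
Product: 23 (1R,3Z,7Z,9S,10R)-9-hydroxy-3,7-dimethyl-10-(propan-2-yl)cyclodeca-3,7-dien-1-yl 4-hydroxy-3-methoxybenzoate (CNP0185892.3)
Conditions: n-Bu4NF, AcOH, THF, 0 °C to rt
Reagents that add atoms: none
Why: Fluoride-mediated desilylation should remove the aryl and the secondary silyl ether in one operation, and the acetic acid buffer should suppress acyl migration from C1–O to C9–O.

Compound list
1 | but-2-yn-1-ol | CC#CCO | starting material
2 | cyclic sodium (Z)-alkenylalanate (five-membered O–Al–C3=C2–C1 ring, two 2-methoxyethoxy groups on Al) | C/C1=C/CO[Al-]1(OCCOC)OCCOC.[Na+] | intermediate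
3 | (Z)-3-iodobut-2-en-1-ol | C/C(I)=C/CO | intermediate
4 | (Z)-3-iodobut-2-enal | C/C(I)=C/C=O | intermediate
5 | (R)-4-benzyl-1,3-thiazolidine-2-thione | S=C1N[C@H](Cc2ccccc2)CS1 | starting material
6 | 3-methylbutanoyl chloride | CC(C)CC(Cl)=O | starting material
7 | (R)-4-benzyl-3-(3-methylbutanoyl)-1,3-thiazolidine-2-thione | CC(C)CC(=O)N1[C@H](Cc2ccccc2)CSC1=S | intermediate
8 | trichlorotitanium (Z)-enolate of 7 | CC(C)/C=C(\O[Ti](Cl)(Cl)Cl)N1[C@H](Cc2ccccc2)CSC1=S | intermediate
9 | (R)-4-benzyl-3-[(2R,3R,4Z)-3-hydroxy-5-iodo-2-(propan-2-yl)hex-4-enoyl]-1,3-thiazolidine-2-thione | C/C(I)=C/[C@H](O)[C@@H](C(C)C)C(=O)N1[C@H](Cc2ccccc2)CSC1=S | intermediate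
10 | (R)-4-benzyl-3-[(2R,3R,4Z)-3-(tert-butyldimethylsilyloxy)-5-iodo-2-(propan-2-yl)hex-4-enoyl]-1,3-thiazolidine-2-thione | C/C(I)=C/[C@H](O[Si](C)(C)C(C)(C)C)[C@@H](C(C)C)C(=O)N1[C@H](Cc2ccccc2)CSC1=S | intermediate
11 | (2R,3R,4Z)-3-(tert-butyldimethylsilyloxy)-5-iodo-2-(propan-2-yl)hex-4-enal | C/C(I)=C/[C@H](O[Si](C)(C)C(C)(C)C)[C@@H](C(C)C)C=O | intermediate
12 | (4R,5S,6R,7Z)-6-(tert-butyldimethylsilyloxy)-8-iodo-2-methyl-5-(propan-2-yl)nona-1,7-dien-4-ol | C/C(I)=C/[C@H](O[Si](C)(C)C(C)(C)C)[C@@H](C(C)C)[C@H](O)CC(C)=C | intermediate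
13 | (4R,5S,6R,7Z)-6-(tert-butyldimethylsilyloxy)-8-iodo-2-methyl-5-(propan-2-yl)nona-1,7-dien-4-yl prop-2-enoate | C/C(I)=C/[C@H](O[Si](C)(C)C(C)(C)C)[C@@H](C(C)C)[C@H](OC(=O)C=C)CC(C)=C | intermediate
14 | (6R)-6-[(3S,4R,5Z)-4-(tert-butyldimethylsilyloxy)-6-iodo-2-methylhept-5-en-3-yl]-4-methyl-5,6-dihydro-2H-pyran-2-one | C/C(I)=C/[C@H](O[Si](C)(C)C(C)(C)C)[C@@H](C(C)C)[C@H]1CC(C)=CC(=O)O1 | intermediate
15 | (6R)-6-[(3S,4R,5Z)-4-(tert-butyldimethylsilyloxy)-6-iodo-2-methylhept-5-en-3-yl]-4-methyl-5,6-dihydro-2H-pyran-2-ol (anomer mixture) | C/C(I)=C/[C@H](O[Si](C)(C)C(C)(C)C)[C@@H](C(C)C)[C@H]1CC(C)=CC(O)O1 | intermediate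
16 | (3Z,6R,7S,8R,9Z)-8-(tert-butyldimethylsilyloxy)-10-iodo-4-methyl-7-(propan-2-yl)undeca-1,3,9-trien-6-ol | C/C(I)=C/[C@H](O[Si](C)(C)C(C)(C)C)[C@@H](C(C)C)[C@H](O)C/C(C)=C\C=C | intermediate
17 | 9-[(3Z,6R,7S,8R,9Z)-8-(tert-butyldimethylsilyloxy)-6-hydroxy-10-iodo-4-methyl-7-(propan-2-yl)undeca-3,9-dien-1-yl]-9-borabicyclo[3.3.1]nonane | C/C(I)=C/[C@H](O[Si](C)(C)C(C)(C)C)[C@@H](C(C)C)[C@H](O)C/C(C)=C\CCB1C2CCCC1CCC2 | intermediate
18 | (1R,3Z,7Z,9S,10S)-9-(tert-butyldimethylsilyloxy)-3,7-dimethyl-10-(propan-2-yl)cyclodeca-3,7-dien-1-ol | O[C@@H]1C/C(C)=C\CC/C(C)=C\[C@H](O[Si](C)(C)C(C)(C)C)[C@H]1C(C)C | intermediate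
19 | vanillic acid (4-hydroxy-3-methoxybenzoic acid) | COc1cc(C(=O)O)ccc1O | starting material
20 | tert-butyldimethylsilyl 4-(tert-butyldimethylsilyloxy)-3-methoxybenzoate | COc1cc(C(=O)O[Si](C)(C)C(C)(C)C)ccc1O[Si](C)(C)C(C)(C)C | intermediate
21 | 4-(tert-butyldimethylsilyloxy)-3-methoxybenzoic acid | COc1cc(C(=O)O)ccc1O[Si](C)(C)C(C)(C)C | intermediate
22 | (1R,3Z,7Z,9S,10S)-9-(tert-butyldimethylsilyloxy)-3,7-dimethyl-10-(propan-2-yl)cyclodeca-3,7-dien-1-yl 4-(tert-butyldimethylsilyloxy)-3-methoxybenzoate | COc1cc(C(=O)O[C@@H]2C/C(C)=C\CC/C(C)=C\[C@H](O[Si](C)(C)C(C)(C)C)[C@H]2C(C)C)ccc1O[Si](C)(C)C(C)(C)C | intermediate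
23 | (1R,3Z,7Z,9S,10R)-9-hydroxy-3,7-dimethyl-10-(propan-2-yl)cyclodeca-3,7-dien-1-yl 4-hydroxy-3-methoxybenzoate | COc1cc(C(=O)O[C@@H]2C/C(C)=C\CC/C(C)=C\[C@H](O)[C@H]2C(C)C)ccc1O | target

Total step count: 15.
Longest linear sequence: 13 steps (steps 1, 2, 4–12, 14 and 15, from but-2-yn-1-ol).

Steps most likely to fail

Step 12 (key step). The ring closure may lose out to intermolecular coupling, to β-hydride elimination from the homoallylic alkylpalladium species, or to protodeboronation, and hydroboration of the conjugated diene may be sluggish or poorly regioselective. The fallback closes the same C6–C7 bond by a nickel cross-electrophile coupling instead of a boron-to-palladium transmetalation. It sets out from 16: hydroboration with 9-BBN and oxidative work-up (NaOH, H2O2) would give the primary alcohol (3Z,6R,7S,8R,9Z)-8-(tert-butyldimethylsilyloxy)-10-iodo-4-methyl-7-(propan-2-yl)undeca-3,9-diene-1,6-diol F1. Selective iodination of the primary hydroxyl (PPh3, I2, imidazole, 0 °C) would give (3Z,6R,7S,8R,9Z)-8-(tert-butyldimethylsilyloxy)-1,10-diiodo-4-methyl-7-(propan-2-yl)undeca-3,9-dien-6-ol F2. Slow addition of F2 to NiI2, 4,4′-di-tert-butyl-2,2′-bipyridine, Mn powder and NaI in DMA would join the alkyl and alkenyl iodides intramolecularly, and the route is rejoined at 18.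

Step 7. Facial selectivity may be poor if the reagent and the α-branched aldehyde are mismatched, and the α-centre of 11 may epimerize before addition. The fallback sets the C1 carbinol by ketone reduction instead of C–C bond formation. It sets out from 12, whatever its epimer ratio at the new carbinol: Dess–Martin oxidation (NaHCO3, CH2Cl2) would converge both epimers on the ketone (5R,6R,7Z)-6-(tert-butyldimethylsilyloxy)-8-iodo-2-methyl-5-(propan-2-yl)nona-1,7-dien-4-one F3. Corey–Bakshi–Shibata reduction with (S)-2-methyl-CBS-oxazaborolidine and catecholborane (toluene, −78 °C), which differentiates the branched C5 side from the methallyl CH2, should then return the (4R)-alcohol, and the route is rejoined at 12.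

Step 11. The basic ylide may enolize the ring-opened (Z)-enal, which would scramble the C3=C4 geometry or move the double bond into conjugation. The fallback replaces the one-step Wittig by a two-step addition–elimination with a non-basic nucleophile. It sets out from 15: addition of Me3SiCH2Li/CeCl3 (THF, −78 °C) to the open aldehyde form would give the β-hydroxysilane (3Z,6R,7S,8R,9Z)-8-(tert-butyldimethylsilyloxy)-10-iodo-4-methyl-7-(propan-2-yl)-1-(trimethylsilyl)undeca-3,9-diene-2,6-diol F4 as a mixture of C2 epimers. Peterson elimination with KH (THF, 0 °C) should then give the terminal diene, and the route is rejoined at 16.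

Further compounds
F1 | step 12 | (3Z,6R,7S,8R,9Z)-8-(tert-butyldimethylsilyloxy)-10-iodo-4-methyl-7-(propan-2-yl)undeca-3,9-diene-1,6-diol | C/C(I)=C/[C@H](O[Si](C)(C)C(C)(C)C)[C@@H](C(C)C)[C@H](O)C/C(C)=C\CCO
F2 | step 12 | (3Z,6R,7S,8R,9Z)-8-(tert-butyldimethylsilyloxy)-1,10-diiodo-4-methyl-7-(propan-2-yl)undeca-3,9-dien-6-ol | C/C(I)=C/[C@H](O[Si](C)(C)C(C)(C)C)[C@@H](C(C)C)[C@H](O)C/C(C)=C\CCI
F3 | step 7 | (5R,6R,7Z)-6-(tert-butyldimethylsilyloxy)-8-iodo-2-methyl-5-(propan-2-yl)nona-1,7-dien-4-one | C/C(I)=C/[C@H](O[Si](C)(C)C(C)(C)C)[C@@H](C(C)C)C(=O)CC(C)=C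
F4 | step 11 | (3Z,6R,7S,8R,9Z)-8-(tert-butyldimethylsilyloxy)-10-iodo-4-methyl-7-(propan-2-yl)-1-(trimethylsilyl)undeca-3,9-diene-2,6-diol (C2 epimers) | C/C(I)=C/[C@H](O[Si](C)(C)C(C)(C)C)[C@@H](C(C)C)[C@H](O)C/C(C)=C\C(O)C[Si](C)(C)C
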